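Read this first.

| flask | starting complex | incoming ligand | capture agent | temperature | remark | time |
|---|---|---|---|---|---|---|
| beta | 0.50 M | 1 equiv | 10 mM | 45 °C | run made earlier |  |
| gamma | 0.50 M | 0.50 equiv | 10 mM | 56 °C | run made earlier |  |
| theta | 0.50 M | 0.75 equiv | 10 mM | 45 °C | run made earlier |  |
| delta | 0.50 M | 1 equiv | 15 mM | 56 °C | run made earlier |  |
| green | 0.50 M | 1.00 equiv | 10.0 mM |  | everything together at the start at 20 °C, warmed to 50 °C at 8.0 h | 10 h |
| blue | 0.50 M (fed, over 8.0 h) | 1.00 equiv | 10.0 mM | 50 °C | all else is in the flask from the start; the feed brings no volume worth counting | 10 h |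
| violet | 0.50 M | 1.00 equiv | 10.0 mM | 50 °C | everything together at the start | 10 h |
| amber | 0.50 M | 1.00 equiv (fed, over 8.0 h) | 10.0 mM | 50 °C | all else is in the flask from the start; the feed brings no volume worth counting | 10 h |
| ochre | 0.50 M | 1.00 equiv (fed, over 8.0 h) | 10.0 mM |  | the addition at 20 °C, then warmed to 50 °C; the feed brings no volume worth counting | 10 h |

- beta (time / h: side product / %, complex with three exchanged / %): 0.833: 0.8, 0; 1.33: 1.4, 1.2; 2.00: 2.1, 0; 4.00: 2.9, 2.8; 6.00: 6.6, 1.4; 10.0: 10.2, 2.0
- gamma (time / h: side product / %, complex with three exchanged / %): 2.00: 2.6, 0; 4.00: 6.9, 0.4; 6.00: 11.2, 0.7; 8.00: 14.5, 1.3; 10.0: 16.0, 1.1; 12.0: 18.4, 0.9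
- theta (time / h: side product / %, complex with three exchanged / %): 0.833: 0, 0.2; 2.50: 1.8, 0.9; 4.00: 3.4, 0.5; 6.00: 5.8, 0.2; 10.0: 8.9, 0.6; 12.0: 10.9, 1.7
- delta (time / h: side product / %, complex with three exchanged / %): 1.00: 2.6, 0.5; 2.00: 4.4, 0.5; 3.00: 6.7, 1.9; 6.00: 14.0, 2.6; 12.0: 23.9, 4.1

(scatter of a reading: 0.5 percentage points)

- the earlier runs were read with a standard deviation of 0.5 percentage points

* which flask leads in amount of side product, in percent of the starting complex charged ("all alike" within 1.5 percentage points) (green / blue / violet / amber / ochre / all alike)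
* how much side product is there at the end, in percent of the starting complex charged: green
* how much side product is there at the end, in percent of the starting complex charged: blue
* how much side product is there at the end, in percent of the starting complex charged: violet
* how much side product is there at the end, in percent of the starting complex charged: amber
* how much side product is there at the end, in percent of the starting complex charged: ochre

I price each flask with one quantity. The beta run reads 10.2% of side product at 10.0 h and 45 °C, which is 0.0102 h⁻¹ of the charge, and the delta run reads 14.0% at 6.00 h and 56 °C, which is 0.0233 h⁻¹; each reading carries a scatter of 0.5 points. Placing 50 °C between them on a logarithmic scale gives 0.0149 h⁻¹, the warm rate: the fraction of the charge that one hour at 50 °C turns into side product. The same line carried down to 20 °C gives 0.00156 h⁻¹.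

So do not warm green or ochre early: on that line, carried down from runs at 45 °C and 56 °C, a warm hour is priced at ten times a cold one, and that is an estimate, not a reading. Violet stands warm throughout, and I expect 14.9% there. Blue receives its starting complex over 8.0 h; I count those hours at half value, which leaves 6.00 h of full hours and 8.91%. Green has 2.00 h warm, and with its cold hours I reckon 4.22%.

The forecast names violet as the leader, with 3.8% for green, 8% for blue, 14% for violet, 11.5% for amber and 3.5% for ochre, and it holds that “Ligand dependence is weak”. My violet stands higher than its figure, and so does my green.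

    starting complex + incoming ligand ⇌ leaving ligand + complex with one exchanged (K = 2.10, k = 0.0240 M⁻¹ min⁻¹, Ea = 85.0 kJ mol⁻¹, ΔH = −29.0 kJ mol⁻¹)
    complex with one exchanged + incoming ligand ⇌ leaving ligand + complex with two exchanged (K = 1.00, k = 0.0230 M⁻¹ min⁻¹, Ea = 64.0 kJ mol⁻¹, ΔH = −35.0 kJ mol⁻¹)
    complex with two exchanged + incoming ligand ⇌ leaving ligand + complex with three exchanged (K = 1.60, k = 0.00250 M⁻¹ min⁻¹, Ea = 63.0 kJ mol⁻¹, ΔH = 3.00 kJ mol⁻¹)
    complex with one exchanged + capture agent → trapped intermediate (k = 0.00220 M⁻¹ min⁻¹, Ea = 89.0 kJ mol⁻¹)
    leaving ligand + starting complex → side product (k = 0.00200 M⁻¹ min⁻¹, Ea = 70.0 kJ mol⁻¹)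
    incoming ligand → decomposition product (k = 7.40 × 10⁻⁶ min⁻¹, Ea = 121 kJ mol⁻¹)
    (constants at 50 °C)

Violet leads at 14.4%, with amber at 10.8%, blue at 8.39%, green at 3.61% and ochre at 3.22%. At 10.0 h violet holds 33.5% of starting complex and 0.292 M of leaving ligand, the pair the scheme joins into side product. At the warm rate, ochre's 3.22% equals 2.16 h warm hours. Ochre read at 25 h has had 17.0 h warm, which the warm rate prices at 25.3%; that flask holds 21.7%.

The data are calculated with made-up constants.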